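**Retrosynthetic overview** (carbons counted from the carboxyl carbon)
1. The 2,5-dioxo-2,5-dihydrofuran (maleic anhydride) ring is unveiled last from a 3-alkylfuran ring (singlet oxygen, then Jones oxidation), as in the presumed biogenesis from a furanoterpenoid; the furan ring is bought as 3-bromofuran, so no ring is constructed.
2. Key disconnection C4–C5: an enantioselective, reductive "head-to-tail prenyl transfer", a Cu–H/Pd-catalysed hydroallylation of achiral methyl 3-methylbut-3-enoate (C1–C4) with the (2Z,6Z)-allylic carbonate carrying C5–C14 and the furan. One operation forms C4–C5 and the only stereocentre (C3).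
3. Enabling feature: C5 is the allylic CH2 of the trisubstituted C6=C7 Z-alkene (a π-allyl terminus whose far end C7 is fully substituted), and C4–C3(H)(CH3)–C2–C1 is an isopentenyl unit whose C3–H can arrive as hydride on a C3=C4 1,1-disubstituted alkene. The chain alkenes and the furan ring do not react with Cu–H.
4. Allylic partner: neryl acetate supplies C5–C10 with the C6=C7 Z-alkene. The C10=C11 Z-alkene comes from an α-iodo Wittig olefination followed by a stereoretentive B-alkyl Suzuki–Miyaura coupling with the 9-BBN adduct of 3-allylfuran (C12–C14 plus ring).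
5. End game: ester hydrolysis, furan → γ-hydroxybutenolide → anhydride.

Key step: step 8

Assumption: (R)-DTBM-SEGPHOS is taken, by analogy with related Cu–H additions to 1,1-disubstituted alkenes, to deliver the (3R)-ester; if a model run shows the opposite sense, the (S)-ligand is used instead.

**Route**

Step 1
Reactants: 1 neryl acetate, (2Z)-3,7-dimethylocta-2,6-dien-1-yl acetate
Product: 2 (2Z)-5-(3,3-dimethyloxiran-2-yl)-3-methylpent-2-en-1-yl acetate (racemic at the epoxide)
Conditions: mCPBA (1.05 equiv), CH2Cl2, 0 °C
Reagents that add atoms: 3-chloroperoxybenzoic acid, OOC(=O)c1cccc(Cl)c1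
Why: Prilezhaev epoxidation is electrophilic and should select the remote trisubstituted alkene over the 2,3-alkene that is deactivated by the allylic acetate; the new epoxide stereocentre is racemic and is destroyed in step 2.

Step 2
Reactants: 2 (2Z)-5-(3,3-dimethyloxiran-2-yl)-3-methylpent-2-en-1-yl acetate
Product: 4 (2Z)-3-methyl-6-oxohex-2-en-1-yl acetate, via vicinal diol 3 (not isolated)
Conditions: H5IO6 (1.2 equiv), THF/H2O, 0 °C → rt
Reagents that add atoms: none
Why: Periodic acid should hydrolyse the epoxide to the vicinal diol and cleave it in the same flask (Malaprade glycol cleavage) to the aldehyde and acetone, leaving the Z-allylic acetate untouched.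

Step 3
Reactants: 4 (2Z)-3-methyl-6-oxohex-2-en-1-yl acetate
Product: 5 (2Z,6Z)-7-iodo-3-methylocta-2,6-dien-1-yl acetate
Conditions: [Ph3PCH2CH3]I, n-BuLi, THF, rt; I2, −78 °C; NaHMDS, −78 → −20 °C; then 4, −78 °C → rt
Reagents that add atoms: ethyltriphenylphosphonium iodide, CC[P+](c1ccccc1)(c1ccccc1)c1ccccc1.[I-]; iodine, II
Why: Wittig olefination with the α-iodo ylide Ph3P=C(I)CH3 made in the flask is a known Z-selective entry to 2-iodoalk-2-enes, placing iodine cis to the chain and thereby fixing the geometry of the second trisubstituted alkene.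

Step 4
Reactants: 5 (2Z,6Z)-7-iodo-3-methylocta-2,6-dien-1-yl acetate
Product: 6 (2Z,6Z)-7-iodo-3-methylocta-2,6-dien-1-ol
Conditions: K2CO3 (0.2 equiv), MeOH, 0 °C → rt
Reagents that add atoms: none
Why: Base-catalysed transesterification with methanol removes the acetate, which Pd(0) would ionise in step 6, while the vinyl iodide is inert.

Step 5
Reactants: 7 3-bromofuran
Product: 9 3-(prop-2-en-1-yl)furan, via furan-3-yllithium 8 (not isolated)
Conditions: n-BuLi (1.0 equiv), THF, −78 °C; then CuBr·SMe2 (10 mol%), allyl bromide, −78 → −20 °C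
Reagents that add atoms: allyl bromide, C=CCBr
Why: Bromine–lithium exchange at −78 °C gives the 3-lithiofuran without migration to the 2-position, and copper-catalysed allylation installs the three-carbon arm.

Step 6
Reactants: 9 3-(prop-2-en-1-yl)furan; 6 (2Z,6Z)-7-iodo-3-methylocta-2,6-dien-1-ol
Product: 11 (2Z,6Z)-10-(furan-3-yl)-3,7-dimethyldeca-2,6-dien-1-ol, via B-alkyl-9-BBN 10 (not isolated)
Conditions: 9-BBN, THF, 0 °C → rt; then 6, PdCl2(dppf) (5 mol%), Ph3As, Cs2CO3, DMF/H2O, rt
Reagents that add atoms: none
Why: 9-BBN hydroborates only the terminal alkene, anti-Markovnikov, and the B-alkyl Suzuki–Miyaura coupling proceeds with retention at the vinyl iodide, so the new chain ends cis to the C5 methylene and the 6Z geometry is secured.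

Step 7
Reactants: 11 (2Z,6Z)-10-(furan-3-yl)-3,7-dimethyldeca-2,6-dien-1-ol
Product: 12 (2Z,6Z)-10-(furan-3-yl)-3,7-dimethyldeca-2,6-dien-1-yl methyl carbonate
Conditions: ClCO2Me, pyridine, CH2Cl2, 0 °C
Reagents that add atoms: methyl chloroformate, COC(Cl)=O
Why: Acylation of the primary allylic alcohol gives the carbonate, which Pd(0) ionises without added base and which supplies the methoxide needed for Cu–H turnover in step 8.

Step 8
Reactants: 12 (2Z,6Z)-10-(furan-3-yl)-3,7-dimethyldeca-2,6-dien-1-yl methyl carbonate; 13 methyl 3-methylbut-3-enoate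
Product: 14 methyl (3R,6Z,10Z)-14-(furan-3-yl)-3,7,11-trimethyltetradeca-6,10-dienoate
Conditions: Cu(OAc)2 (5 mol%), Pd(OAc)2 (2.5 mol%), (R)-DTBM-SEGPHOS (8 mol%), (MeO)2MeSiH (2 equiv, slow addition), 13 (2 equiv), THF, 25–40 °C
Reagents that add atoms: none
Why: Proposed new method: Cu–H carrying the chiral bisphosphine adds across the 1,1-disubstituted alkene of 13 with copper at the CH2 terminus and hydride at the methyl-bearing carbon, Pd(0) ionises carbonate 12 to a π-allyl-Pd methoxide with loss of CO2, the primary alkyl group passes from Cu to Pd and C–C reductive elimination at the unsubstituted allyl terminus gives 14, while Cu–OMe is returned to Cu–H by the silane so that no external base is needed. The closest known reaction types are the Cu–H anti-Markovnikov hydroamination of 1,1-disubstituted alkenes (β-stereocentre set in the hydrocupration), dual Cu–H/Pd hydroarylation of alkenes and Cu/Pd-cooperative capture of alkylcopper intermediates by π-allyl-Pd; their union with an unactivated alkene and a γ,γ-disubstituted Z-allyl partner is what is new. No ring is closed. The single new stereocentre (C3 of 14) is fixed by the ligand in the enantio-determining hydride delivery and is not at risk afterwards because all later bond changes occur at the neighbouring primary carbon. The step needs linear coupling with retention of the 2Z-alkene and chemoselectivity for one of three C=C bonds beside the furan: the fully substituted far terminus of the allyl unit and inner-sphere reductive elimination direct bond formation to the CH2 end, syn/anti exchange of the π-allyl would require a σ-Pd at the tertiary carbon and should be slower than coupling, the carbonate is inert to direct SN2′ attack by alkylcopper, one chiral ligand serves both metals so that no achiral Cu–H arises, and trisubstituted alkenes and furans do not insert into Cu–H. Slow addition of the silane and excess 13 should keep hydride reduction of the π-allyl in check.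

Step 9
Reactants: 14 methyl (3R,6Z,10Z)-14-(furan-3-yl)-3,7,11-trimethyltetradeca-6,10-dienoate
Product: 16 (3R,6Z,10Z)-14-(furan-3-yl)-3,7,11-trimethyltetradeca-6,10-dienoic acid, via lithium carboxylate 15 (not isolated)
Conditions: LiOH, THF/MeOH/H2O, rt; then 1 M HCl to pH 3, 0 °C
Reagents that add atoms: lithium hydroxide, [Li+].[OH-]
Why: Saponification (BAc2) of the unhindered methyl ester; the stereocentre is β to the carbonyl and cannot epimerise, and the furan tolerates the brief cold acidification.

Step 10
Reactants: 16 (3R,6Z,10Z)-14-(furan-3-yl)-3,7,11-trimethyltetradeca-6,10-dienoic acid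
Product: 18 (3R,6Z,10Z)-14-(2-hydroxy-5-oxo-2,5-dihydrofuran-3-yl)-3,7,11-trimethyltetradeca-6,10-dienoic acid, via furan endoperoxide 17 (not isolated)
Conditions: O2, hν (visible), tetraphenylporphyrin (cat.), i-Pr2NEt (2 equiv), CH2Cl2, −78 °C
Reagents that add atoms: oxygen, O=O
Why: The [4+2] cycloaddition of singlet oxygen to the electron-rich furan should be much faster at −78 °C than the ene reaction of trisubstituted alkenes, and the hindered amine triggers Kornblum–DeLaMare fragmentation of the endoperoxide to the γ-hydroxybutenolide (lactol epimers, of no consequence).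

Step 11
Reactants: 18 (3R,6Z,10Z)-14-(2-hydroxy-5-oxo-2,5-dihydrofuran-3-yl)-3,7,11-trimethyltetradeca-6,10-dienoic acid
Product: 19 (3R,6Z,10Z)-14-(2,5-dioxo-2,5-dihydrofuran-3-yl)-3,7,11-trimethyltetradeca-6,10-dienoic acid
Conditions: CrO3, H2SO4 (Jones reagent), acetone, 0 °C; toluene azeotrope on isolation
Reagents that add atoms: none
Why: Jones oxidation converts the hemiacylal C–H/O–H into the second carbonyl of the cyclic anhydride, while the carboxylic acid and the two trisubstituted alkenes should survive the short cold exposure and any ring-opened diacid recloses on azeotropic drying.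

**Compound list**
1 | neryl acetate, (2Z)-3,7-dimethylocta-2,6-dien-1-yl acetate | CC(C)=CCC/C(C)=C\COC(C)=O | starting material
2 | (2Z)-5-(3,3-dimethyloxiran-2-yl)-3-methylpent-2-en-1-yl acetate (racemic) | CC1(C)OC1CC/C(C)=C\COC(C)=O | intermediate
3 | (2Z)-6,7-dihydroxy-3,7-dimethyloct-2-en-1-yl acetate | CC(C)(O)C(O)CC/C(C)=C\COC(C)=O | intermediate
4 | (2Z)-3-methyl-6-oxohex-2-en-1-yl acetate | O=CCC/C(C)=C\COC(C)=O | intermediate
5 | (2Z,6Z)-7-iodo-3-methylocta-2,6-dien-1-yl acetate | C/C(I)=C/CC/C(C)=C\COC(C)=O | intermediate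
6 | (2Z,6Z)-7-iodo-3-methylocta-2,6-dien-1-ol | C/C(I)=C/CC/C(C)=C\CO | intermediate
7 | 3-bromofuran | Brc1ccoc1 | starting material
8 | furan-3-yllithium | [Li]c1ccoc1 | intermediate
9 | 3-(prop-2-en-1-yl)furan | C=CCc1ccoc1 | intermediate
10 | 9-[3-(furan-3-yl)propyl]-9-borabicyclo[3.3.1]nonane | C(CCc1ccoc1)B1C2CCCC1CCC2 | intermediate
11 | (2Z,6Z)-10-(furan-3-yl)-3,7-dimethyldeca-2,6-dien-1-ol | C/C(=C/CO)CC/C=C(/C)CCCc1ccoc1 | intermediate
12 | (2Z,6Z)-10-(furan-3-yl)-3,7-dimethyldeca-2,6-dien-1-yl methyl carbonate | C/C(=C/COC(=O)OC)CC/C=C(/C)CCCc1ccoc1 | intermediate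
13 | methyl 3-methylbut-3-enoate | C=C(C)CC(=O)OC | starting material
14 | methyl (3R,6Z,10Z)-14-(furan-3-yl)-3,7,11-trimethyltetradeca-6,10-dienoate | C/C(=C/CC[C@@H](C)CC(=O)OC)CC/C=C(/C)CCCc1ccoc1 | intermediate
15 | lithium (3R,6Z,10Z)-14-(furan-3-yl)-3,7,11-trimethyltetradeca-6,10-dienoate | C/C(=C/CC[C@@H](C)CC(=O)[O-])CC/C=C(/C)CCCc1ccoc1.[Li+] | intermediate
16 | (3R,6Z,10Z)-14-(furan-3-yl)-3,7,11-trimethyltetradeca-6,10-dienoic acid | C/C(=C/CC[C@@H](C)CC(=O)O)CC/C=C(/C)CCCc1ccoc1 | intermediate
17 | (3R,6Z,10Z)-3,7,11-trimethyl-14-(2,3,7-trioxabicyclo[2.2.1]hept-5-en-5-yl)tetradeca-6,10-dienoic acid | C/C(=C/CC[C@@H](C)CC(=O)O)CC/C=C(/C)CCCC1=CC2OOC1O2 | intermediate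
18 | (3R,6Z,10Z)-14-(2-hydroxy-5-oxo-2,5-dihydrofuran-3-yl)-3,7,11-trimethyltetradeca-6,10-dienoic acid (lactol epimers) | C/C(=C/CC[C@@H](C)CC(=O)O)CC/C=C(/C)CCCC1=CC(=O)OC1O | intermediate
19 | (3R,6Z,10Z)-14-(2,5-dioxo-2,5-dihydrofuran-3-yl)-3,7,11-trimethyltetradeca-6,10-dienoic acid | C/C(=C/CC[C@@H](C)CC(=O)O)CC/C=C(/C)CCCC1=CC(=O)OC1=O | target

**Step count**
Total: 11 steps. Longest linear sequence: 10 steps (steps 1–4 and 6–11; step 5 is the side branch).

**Steps most likely to fail, with fallbacks**

1. Step 8 (Proposed new method). What may go wrong: hydride transfer to the π-allyl-Pd (reductive loss of the carbonate), coupling at the substituted allyl terminus or Z→E isomerisation of the allyl unit, and weak enantiofacial discrimination between CH3 and CH2CO2Me in the hydrocupration. The fallback uses known chemistry with a chiral-pool stereocentre, sets out from 11 and rejoins at 14. Alcohol 11 is mesylated (MsCl, 2,4,6-collidine, DMF, 0 °C) to (2Z,6Z)-10-(furan-3-yl)-3,7-dimethyldeca-2,6-dien-1-yl methanesulfonate F1, which LiCl displaces in the same flask to give 3-[(4Z,8Z)-10-chloro-4,8-dimethyldeca-4,8-dien-1-yl]furan F2. Purchased (R)-3-methylglutaric acid monomethyl ester, OC(=O)C[C@@H](C)CC(=O)OC, undergoes Hunsdiecker-type iododecarboxylation (PhI(OAc)2, I2, hν, cyclohexane) to methyl (3S)-4-iodo-3-methylbutanoate F3. Iodine–zinc exchange (Et2Zn, CuI cat., 50 °C, then removal of EtI and excess Et2Zn) gives bis[(2S)-4-methoxy-2-methyl-4-oxobutyl]zinc F4. Cobalt(II) bromide-catalysed allylation of F4 with F2 (THF/NMP, −10 °C), a reaction type known to proceed by SN2 substitution with retention of the alkene geometry of neryl-type chlorides, should then give 14.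

2. Step 3. What may go wrong: erosion of the Z-selectivity of the olefination and decomposition of the thermally labile α-iodo ylide before it meets the aldehyde. The fallback sets out from 4 and rejoins at 11; here the geometry is decided by the site-selectivity of oxidative addition instead. Dibromo-olefination of 4 (CBr4, PPh3, Zn, CH2Cl2; first stage of the Corey–Fuchs sequence) gives (2Z)-7,7-dibromo-3-methylhepta-2,6-dien-1-yl acetate F5. Methanolysis (K2CO3, MeOH) gives (2Z)-7,7-dibromo-3-methylhepta-2,6-dien-1-ol F6. A trans-selective Negishi monomethylation (Me2Zn, PdCl2(DPEphos), THF) replaces the bromine trans to the chain and gives (2Z,6Z)-7-bromo-3-methylocta-2,6-dien-1-ol F7. B-alkyl Suzuki–Miyaura coupling of F7 with borane 10 (Pd(t-Bu3P)2, Cs2CO3), with retention, should give 11.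

3. Step 10. What may go wrong: competing ene reaction of singlet oxygen at the two trisubstituted alkenes and over-oxidation of the product. The fallback sets out from 16 and rejoins at 18 or, through the regioisomer, at 19. It replaces the photo-oxygenation by a polar oxidation of the furan with buffered sodium chlorite (NaClO2, NaH2PO4, t-BuOH/H2O, excess 2-methylbut-2-ene as hypochlorite scavenger). This should give 18 and/or its regioisomer (3R,6Z,10Z)-14-(5-hydroxy-2-oxo-2,5-dihydrofuran-3-yl)-3,7,11-trimethyltetradeca-6,10-dienoic acid F8, both of which the Jones oxidation of step 11 converts into 19.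

**Further compounds**
F1 | step 8 | (2Z,6Z)-10-(furan-3-yl)-3,7-dimethyldeca-2,6-dien-1-yl methanesulfonate | C/C(=C/COS(C)(=O)=O)CC/C=C(/C)CCCc1ccoc1
F2 | step 8 | 3-[(4Z,8Z)-10-chloro-4,8-dimethyldeca-4,8-dien-1-yl]furan | C/C(=C/CCl)CC/C=C(/C)CCCc1ccoc1
F3 | step 8 | methyl (3S)-4-iodo-3-methylbutanoate | IC[C@@H](C)CC(=O)OC
F4 | step 8 | bis[(2S)-4-methoxy-2-methyl-4-oxobutyl]zinc | COC(=O)C[C@H](C)C[Zn]C[C@@H](C)CC(=O)OC
F5 | step 3 | (2Z)-7,7-dibromo-3-methylhepta-2,6-dien-1-yl acetate | BrC(Br)=CCC/C(C)=C\COC(C)=O
F6 | step 3 | (2Z)-7,7-dibromo-3-methylhepta-2,6-dien-1-ol | BrC(Br)=CCC/C(C)=C\CO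
F7 | step 3 | (2Z,6Z)-7-bromo-3-methylocta-2,6-dien-1-ol | C/C(Br)=C/CC/C(C)=C\CO
F8 | step 10 | (3R,6Z,10Z)-14-(5-hydroxy-2-oxo-2,5-dihydrofuran-3-yl)-3,7,11-trimethyltetradeca-6,10-dienoic acid | C/C(=C/CC[C@@H](C)CC(=O)O)CC/C=C(/C)CCCC1=CC(O)OC1=O
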